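**Retrosynthetic overview**

1. The target is W-(4β→6)-X-(4β→8)-Y-(4β→6)-Z, where W, Y and Z are (−)-epicatechin units and X is a (−)-epiafzelechin unit (all 2R,3R, every C4 bond trans to the 3-OH). The last step is one hydrogenolysis that removes 15 benzyl ethers and 4 aryl bromides.
2. Each interflavan bond is traced back to a C4–O bond. DDQ turns a C4–H into a C4–O ether (on a monomer, then the dimer, then the trimer), and that ether is ionised for coupling in the order W→X (C6), X→Y (C8), Y→Z (C6). Bromine at C8 (and C6) blocks the other ring-A positions.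
3. Units W, Y and Z come from (−)-epicatechin with their rings intact (benzylation, bromination, C4 etherification).
4. Unit X is built new: ring A from 3,5-bis(benzyloxy)phenol, ring B from 4-(benzyloxy)benzaldehyde. A Friedel–Crafts allylation makes C4–C4a, then ring C is closed by C–O bond formation (epoxidation, then the phenol oxygen opens the epoxide 6-endo at C2). This is the only ring formed in the route.
5. C2 and C3 of unit X are set after ring closure: oxidation to the racemic flavan-3-one, then a dynamic kinetic resolution by asymmetric hydrogenation (the new step) gives the 2R,3R cis alcohol.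

Assumption: (−)-epicatechin, 3,5-bis(benzyloxy)phenol and 4-(benzyloxy)benzaldehyde are taken as catalogue chemicals.

**Route**

Step 1
Reactants: 1 (−)-epicatechin
Product: 2 5,7,3',4'-tetra-O-benzyl-(−)-epicatechin (2R,3R)
Conditions: BnBr (4.4 equiv), K2CO3, DMF, 0 °C → rt
Reagents that add atoms: benzyl bromide, BrCc1ccccc1
Why: Williamson ether synthesis; K2CO3 deprotonates only the four phenols (not the secondary 3-OH), and the mild base at ≤ 25 °C leaves C2 and C3 untouched.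

Step 2
Reactants: 2 5,7,3',4'-tetra-O-benzyl-(−)-epicatechin
Product: 3 8-bromo-5,7,3',4'-tetra-O-benzyl-(−)-epicatechin (2R,3R)
Conditions: NBS (1.0 equiv), CH2Cl2, −78 → 0 °C
Reagents that add atoms: N-bromosuccinimide, O=C1CCC(=O)N1Br
Why: Electrophilic aromatic bromination; C8 is the most nucleophilic ring-A carbon of benzylated flavan-3-ols, so one equivalent of NBS gives the 8-bromide and leaves only C6 free for the later coupling.

Step 3
Reactants: 2 5,7,3',4'-tetra-O-benzyl-(−)-epicatechin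
Product: 4 (2R,3R,4S)-4-(2-ethoxyethoxy)-5,7,3',4'-tetra-O-benzylepicatechin (4β ether, trans to 3-OH)
Conditions: DDQ (2 equiv), 2-ethoxyethanol (5 equiv), CH2Cl2, rt
Reagents that add atoms: 2-ethoxyethanol, CCOCCO
Why: Oxidative benzylic C–H etherification; DDQ abstracts hydride from C4 to give the ring-A-stabilised cation, and the alcohol adds to the face anti to the 3-OH, forming the C4–O bond as the 4β ether.

Step 4
Reactants: 4 (2R,3R,4S)-4-(2-ethoxyethoxy)-5,7,3',4'-tetra-O-benzylepicatechin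
Product: 5 (2R,3R,4S)-6,8-dibromo-4-(2-ethoxyethoxy)-5,7,3',4'-tetra-O-benzylepicatechin (electrophile for unit W)
Conditions: NBS (2.05 equiv), CH2Cl2, −20 → 0 °C
Reagents that add atoms: N-bromosuccinimide, O=C1CCC(=O)N1Br
Why: Twofold electrophilic aromatic bromination with neutral NBS (no acid is formed, so the C4 ether survives) blocks both ring-A carbons, so this electrophile cannot act as a nucleophile.

Step 5
Reactants: 6 4-(benzyloxy)benzaldehyde
Product: 7 rac-1-[4-(benzyloxy)phenyl]prop-2-en-1-ol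
Conditions: CH2=CHMgBr (1.2 equiv), THF, 0 °C; then H2O
Reagents that add atoms: vinylmagnesium bromide, C=C[Mg]Br
Why: Grignard 1,2-addition to the aldehyde gives the racemic 1-aryl allyl alcohol, a mild precursor of the aryl-allyl cation (its stereocentre is lost in step 6).

Step 6
Reactants: 7 rac-1-[4-(benzyloxy)phenyl]prop-2-en-1-ol; 8 3,5-bis(benzyloxy)phenol (3 equiv, excess recovered)
Product: 9 (E)-3,5-bis(benzyloxy)-2-{3-[4-(benzyloxy)phenyl]prop-2-en-1-yl}phenol
Conditions: H2SO4 on SiO2 (cat.), CH2Cl2, 0 °C → rt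
Reagents that add atoms: none
Why: Friedel–Crafts allylation (SN1′ type); the acid ionises 7 with loss of water to the 4-benzyloxyphenyl-allyl cation, which is attacked at its unsubstituted terminus by the carbon ortho to the free OH of 8, giving the conjugated E-alkene and the future C4–C4a bond.

Step 7
Reactants: 9 (E)-3,5-bis(benzyloxy)-2-{3-[4-(benzyloxy)phenyl]prop-2-en-1-yl}phenol
Product: 11 racemic 2,3-trans-5,7-bis(benzyloxy)-2-[4-(benzyloxy)phenyl]chroman-3-ol, via trans-epoxide 10 (not isolated)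
Conditions: mCPBA (1.1 equiv), CH2Cl2, 0 °C → rt
Reagents that add atoms: meta-chloroperoxybenzoic acid, OOC(=O)c1cccc(Cl)c1
Why: Prilezhaev epoxidation of the electron-rich styrene, then acid-catalysed (3-chlorobenzoic acid formed in situ) 6-endo epoxide opening by the phenol oxygen at the benzylic carbon closes ring C through the O1–C2 bond and leaves the C3–O bond; the product is mainly 2,3-trans, and since both centres are reset in steps 8 and 9 the ratio does not matter.

Step 8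
Reactants: 11 racemic 2,3-trans-5,7-bis(benzyloxy)-2-[4-(benzyloxy)phenyl]chroman-3-ol
Product: 12 rac-5,7-bis(benzyloxy)-2-[4-(benzyloxy)phenyl]chroman-3-one
Conditions: Dess–Martin periodinane (1.3 equiv), wet CH2Cl2, rt
Reagents that add atoms: none
Why: Dess–Martin oxidation of the secondary alcohol gives the flavan-3-one, whose C2–H is now acidic (needed for step 9); benzyl ethers are inert.

Step 9
Reactants: 12 rac-5,7-bis(benzyloxy)-2-[4-(benzyloxy)phenyl]chroman-3-one
Product: 13 (2R,3R)-5,7-bis(benzyloxy)-2-[4-(benzyloxy)phenyl]chroman-3-ol (5,7,4'-tri-O-benzyl-(−)-epiafzelechin)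
Conditions: RuCl2[(S)-xylBINAP][(S)-DAIPEN] (1 mol %; the mirror-image complex if a first run gives the 2S,3S alcohol), t-BuOK (5 mol %), H2 (10 atm), i-PrOH/THF 1:1, 25 °C, degassed
Reagents that add atoms: none
Why: Proposed new method: dynamic kinetic resolution by asymmetric hydrogenation of a racemic 2-aryl-chroman-3-one, a substrate class on which it has not been shown; the C2–H (alpha to C=O, benzylic and alpha to the ring oxygen) epimerises through the potassium enolate faster than the divalent ruthenium hydride/diamine N–H pair reduces the ketone, the chiral catalyst reduces one ketone enantiomer preferentially and delivers hydride to the face anti to the 2-aryl group, which gives the 2,3-cis alcohol and sets C2 (R) and C3 (R) together; the closest known reaction type is the Noyori-type DKR hydrogenation of 2-aryl- and 2-aryloxy-cycloalkanones to cis alcohols.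

Step 10
Reactants: 13 5,7,4'-tri-O-benzyl-(−)-epiafzelechin
Product: 14 8-bromo-5,7,4'-tri-O-benzyl-(−)-epiafzelechin (2R,3R)
Conditions: NBS (1.0 equiv), CH2Cl2, −78 → 0 °C
Reagents that add atoms: N-bromosuccinimide, O=C1CCC(=O)N1Br
Why: Electrophilic aromatic bromination at C8 (same selectivity as in step 2) leaves C6 as the only nucleophilic ring-A carbon of unit X.

Step 11
Reactants: 5 6,8-dibromo-4β-(2-ethoxyethoxy)-tetra-O-benzylepicatechin (1.5 equiv); 14 8-bromo-5,7,4'-tri-O-benzyl-(−)-epiafzelechin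
Product: 15 dimer W–X: 6,8-dibromo-5,7,3',4'-tetra-O-benzylepicatechin-(4β→6)-8-bromo-5,7,4'-tri-O-benzylepiafzelechin
Conditions: TMSOTf (0.2 equiv), CH2Cl2, −78 → −30 °C; then NaHCO3 (aq)
Reagents that add atoms: none
Why: Lewis-acid-promoted SN1 Friedel–Crafts alkylation; TMSOTf ionises the C4–O bond of 5 and the cation is attacked by C6 of 14, the only unblocked ring-A carbon in the flask, from the face anti to the 3-OH of unit W, which sets C4 of unit W as 4β (3,4-trans).

Step 12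
Reactants: 15 dimer W–X
Product: 16 dimer W–X carrying a 4β-(2-ethoxyethoxy) group on unit X
Conditions: DDQ (2.5 equiv), 2-ethoxyethanol (10 equiv), CH2Cl2, rt
Reagents that add atoms: 2-ethoxyethanol, CCOCCO
Why: DDQ oxidative C–H etherification at the only ring-C CH2 of the dimer (C4 of unit X, whose axial C–H is aligned with the trioxygenated ring A), while the C4–H of unit W is a hindered diarylmethine C–H poorly aligned with either ring and the OCH2Ph groups of plain benzyl ethers react far more slowly; the alcohol adds anti to the 3-OH.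

Step 13
Reactants: 16 dimer W–X with 4β-(2-ethoxyethoxy) on unit X; 2 5,7,3',4'-tetra-O-benzyl-(−)-epicatechin (3 equiv, excess recovered)
Product: 17 trimer W–X–Y: dimer W–X-(4β→8)-5,7,3',4'-tetra-O-benzylepicatechin
Conditions: TMSOTf (0.2 equiv), CH2Cl2, −78 °C; then NaHCO3 (aq)
Reagents that add atoms: none
Why: Friedel–Crafts alkylation of the flavan-4-yl cation of unit X by C8 of 2 (far more reactive than C6 in benzylated flavan-3-ols), anti to the 3-OH, sets C4 of unit X as 4β; the electrophile has no free ring-A carbon and cannot self-condense.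

Step 14
Reactants: 17 trimer W–X–Y
Product: 18 trimer W–X–Y carrying a 4β-(2-ethoxyethoxy) group on unit Y
Conditions: DDQ (2.5 equiv), 2-ethoxyethanol (10 equiv), CH2Cl2, rt
Reagents that add atoms: 2-ethoxyethanol, CCOCCO
Why: DDQ oxidative C–H etherification at the only ring-C CH2 left in the molecule (C4 of unit Y), with the alcohol adding anti to the 3-OH.

Step 15
Reactants: 18 trimer W–X–Y with 4β-(2-ethoxyethoxy) on unit Y; 3 8-bromo-5,7,3',4'-tetra-O-benzyl-(−)-epicatechin (5 equiv, excess recovered)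
Product: 19 protected tetramer W-(4β→6)-X-(4β→8)-Y-(4β→6)-Z (15 benzyl ethers, 4 aryl bromides)
Conditions: TMSOTf (0.5 equiv), CH2Cl2, −78 → −30 °C; then NaHCO3 (aq)
Reagents that add atoms: none
Why: Friedel–Crafts alkylation at C6 of 3 (C8 is blocked by Br, and 3 is in excess to outrun attack by C6 of unit Y of a second trimer), anti to the 3-OH of unit Y, sets the last stereocentre (C4 of unit Y, 4β).

Step 16
Reactants: 19 protected tetramer
Product: 20 epicatechin-(4β→6)-epiafzelechin-(4β→8)-epicatechin-(4β→6)-epicatechin (CNP0103636.1)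
Conditions: H2 (1 atm), 20% Pd(OH)2 on carbon, Et3N (6 equiv), THF/MeOH/H2O, rt; Sephadex LH-20
Reagents that add atoms: none
Why: Palladium-catalysed hydrogenolysis of the 15 benzyl ethers and hydrodehalogenation of the 4 aryl bromides in one operation; Et3N takes up HBr, so the acid-labile interflavan bonds and all 11 stereocentres are untouched.

**Compound list**

1 | (−)-epicatechin | O[C@@H]1Cc2c(O)cc(O)cc2O[C@@H]1c1ccc(O)c(O)c1 | starting material
2 | 5,7,3',4'-tetra-O-benzyl-(−)-epicatechin | O[C@@H]1Cc2c(OCc3ccccc3)cc(OCc3ccccc3)cc2O[C@@H]1c1ccc(OCc2ccccc2)c(OCc2ccccc2)c1 | intermediate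
3 | 8-bromo-5,7,3',4'-tetra-O-benzyl-(−)-epicatechin | O[C@@H]1Cc2c(OCc3ccccc3)cc(OCc3ccccc3)c(Br)c2O[C@@H]1c1ccc(OCc2ccccc2)c(OCc2ccccc2)c1 | intermediate
4 | (2R,3R,4S)-4-(2-ethoxyethoxy)-5,7,3',4'-tetra-O-benzylepicatechin | O[C@@H]1[C@@H](OCCOCC)c2c(OCc3ccccc3)cc(OCc3ccccc3)cc2O[C@@H]1c1ccc(OCc2ccccc2)c(OCc2ccccc2)c1 | intermediate
5 | (2R,3R,4S)-6,8-dibromo-4-(2-ethoxyethoxy)-5,7,3',4'-tetra-O-benzylepicatechin | O[C@@H]1[C@@H](OCCOCC)c2c(OCc3ccccc3)c(Br)c(OCc3ccccc3)c(Br)c2O[C@@H]1c1ccc(OCc2ccccc2)c(OCc2ccccc2)c1 | intermediate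
6 | 4-(benzyloxy)benzaldehyde | O=Cc1ccc(OCc2ccccc2)cc1 | starting material
7 | rac-1-[4-(benzyloxy)phenyl]prop-2-en-1-ol | C=CC(O)c1ccc(OCc2ccccc2)cc1 | intermediate
8 | 3,5-bis(benzyloxy)phenol | Oc1cc(OCc2ccccc2)cc(OCc2ccccc2)c1 | starting material
9 | (E)-3,5-bis(benzyloxy)-2-{3-[4-(benzyloxy)phenyl]prop-2-en-1-yl}phenol | Oc1cc(OCc2ccccc2)cc(OCc2ccccc2)c1C/C=C/c1ccc(OCc2ccccc2)cc1 | intermediate
10 | trans-epoxide of 9, racemate (both enantiomers written) | Oc1cc(OCc2ccccc2)cc(OCc2ccccc2)c1C[C@@H]1O[C@H]1c1ccc(OCc2ccccc2)cc1.Oc1cc(OCc2ccccc2)cc(OCc2ccccc2)c1C[C@H]1O[C@@H]1c1ccc(OCc2ccccc2)cc1 | intermediate (not isolated)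
11 | 2,3-trans-5,7-bis(benzyloxy)-2-[4-(benzyloxy)phenyl]chroman-3-ol, racemate (both enantiomers written) | O[C@H]1Cc2c(OCc3ccccc3)cc(OCc3ccccc3)cc2O[C@@H]1c1ccc(OCc2ccccc2)cc1.O[C@@H]1Cc2c(OCc3ccccc3)cc(OCc3ccccc3)cc2O[C@H]1c1ccc(OCc2ccccc2)cc1 | intermediate
12 | rac-5,7-bis(benzyloxy)-2-[4-(benzyloxy)phenyl]chroman-3-one | O=C1Cc2c(OCc3ccccc3)cc(OCc3ccccc3)cc2OC1c1ccc(OCc2ccccc2)cc1 | intermediate
13 | (2R,3R)-5,7-bis(benzyloxy)-2-[4-(benzyloxy)phenyl]chroman-3-ol (5,7,4'-tri-O-benzyl-(−)-epiafzelechin) | O[C@@H]1Cc2c(OCc3ccccc3)cc(OCc3ccccc3)cc2O[C@@H]1c1ccc(OCc2ccccc2)cc1 | intermediate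
14 | 8-bromo-5,7,4'-tri-O-benzyl-(−)-epiafzelechin | O[C@@H]1Cc2c(OCc3ccccc3)cc(OCc3ccccc3)c(Br)c2O[C@@H]1c1ccc(OCc2ccccc2)cc1 | intermediate
15 | dimer W–X: 6,8-dibromo-tetra-O-benzylepicatechin-(4β→6)-8-bromo-tri-O-benzylepiafzelechin | O[C@@H]1[C@@H](c3c(OCc5ccccc5)c(Br)c4O[C@H](c5ccc(OCc6ccccc6)cc5)[C@H](O)Cc4c3OCc3ccccc3)c2c(OCc3ccccc3)c(Br)c(OCc3ccccc3)c(Br)c2O[C@@H]1c1ccc(OCc2ccccc2)c(OCc2ccccc2)c1 | intermediate
16 | dimer W–X with 4β-(2-ethoxyethoxy) on unit X | O[C@@H]1[C@@H](c3c(OCc5ccccc5)c(Br)c4O[C@H](c5ccc(OCc6ccccc6)cc5)[C@H](O)[C@@H](OCCOCC)c4c3OCc3ccccc3)c2c(OCc3ccccc3)c(Br)c(OCc3ccccc3)c(Br)c2O[C@@H]1c1ccc(OCc2ccccc2)c(OCc2ccccc2)c1 | intermediate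
17 | trimer W–X–Y: dimer W–X-(4β→8)-tetra-O-benzylepicatechin | O[C@@H]1[C@@H](c3c(OCc5ccccc5)c(Br)c4O[C@H](c5ccc(OCc6ccccc6)cc5)[C@H](O)[C@@H](c7c(OCc9ccccc9)cc(OCc9ccccc9)c8c7O[C@H](c7ccc(OCc9ccccc9)c(OCc9ccccc9)c7)[C@H](O)C8)c4c3OCc3ccccc3)c2c(OCc3ccccc3)c(Br)c(OCc3ccccc3)c(Br)c2O[C@@H]1c1ccc(OCc2ccccc2)c(OCc2ccccc2)c1 | intermediate
18 | trimer W–X–Y with 4β-(2-ethoxyethoxy) on unit Y | O[C@@H]1[C@@H](c3c(OCc5ccccc5)c(Br)c4O[C@H](c5ccc(OCc6ccccc6)cc5)[C@H](O)[C@@H](c7c(OCc9ccccc9)cc(OCc9ccccc9)c8c7O[C@H](c7ccc(OCc9ccccc9)c(OCc9ccccc9)c7)[C@H](O)[C@H]8OCCOCC)c4c3OCc3ccccc3)c2c(OCc3ccccc3)c(Br)c(OCc3ccccc3)c(Br)c2O[C@@H]1c1ccc(OCc2ccccc2)c(OCc2ccccc2)c1 | intermediate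
19 | protected tetramer W-(4β→6)-X-(4β→8)-Y-(4β→6)-Z (unit Z = 8-bromo-tetra-O-benzylepicatechin) | O[C@@H]1[C@@H](c3c(OCc5ccccc5)c(Br)c4O[C@H](c5ccc(OCc6ccccc6)cc5)[C@H](O)[C@@H](c7c(OCc9ccccc9)cc(OCc9ccccc9)c8c7O[C@H](c7ccc(OCc9ccccc9)c(OCc9ccccc9)c7)[C@H](O)[C@H]8c5c(OCc7ccccc7)c(Br)c6c(c5OCc5ccccc5)C[C@@H](O)[C@@H](c5ccc(OCc7ccccc7)c(OCc7ccccc7)c5)O6)c4c3OCc3ccccc3)c2c(OCc3ccccc3)c(Br)c(OCc3ccccc3)c(Br)c2O[C@@H]1c1ccc(OCc2ccccc2)c(OCc2ccccc2)c1 | intermediate
20 | epicatechin-(4β→6)-epiafzelechin-(4β→8)-epicatechin-(4β→6)-epicatechin (CNP0103636.1) | Oc1ccc([C@H]2Oc3cc(O)c([C@H]4c5c(O)cc(O)cc5O[C@H](c5ccc(O)c(O)c5)[C@@H]4O)c(O)c3[C@H](c3c(O)cc(O)c4c3O[C@H](c3ccc(O)c(O)c3)[C@H](O)[C@H]4c3c(O)cc4c(c3O)C[C@@H](O)[C@@H](c3ccc(O)c(O)c3)O4)[C@H]2O)cc1 | target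

**Step count and risks**

Total step count: 16. Longest linear sequence: 12 steps (steps 5–16, from 6 to 20).

Steps most likely to fail:

Step 9 (the new reaction). The enantioselectivity and the rate of C2 epimerisation on this substrate class are untested, and the flavan-3-one may not tolerate the base. The fallback sets out from 12 and comes back at 13. It uses known chemistry: reduction of racemic 12 with LiBH(s-Bu)3 (THF, −78 °C) gives the racemic 2,3-cis alcohol F1, and the enantiomers are separated by preparative HPLC on a chiral stationary phase to give 13. The unwanted enantiomer is re-oxidised with Dess–Martin periodinane to 12 and recycled.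

Step 12 (DDQ etherification on the dimer; step 14 stands or falls with it). Risks are slow hydride abstraction from the brominated, crowded unit X and competing oxidation at the diarylmethine C4–H of unit W. The fallback sets out from 14 and comes back at 17, and installs the leaving group before any coupling. DDQ and 2-ethoxyethanol convert monomer 14 into its 4β-(2-ethoxyethoxy) ether F2. 2,6-Dimethylbenzenethiol with BF3·OEt2 (CH2Cl2, −78 °C) exchanges this for the 4β-(2,6-dimethylphenyl)sulfanyl derivative F3. F3 is coupled through its C6 with 5 under BF3·OEt2 (the thioether is not ionised) to give the dimer thioether F4. AgBF4 (THF/CH2Cl2, 0 °C) then ionises the C–S bond of F4 in the presence of 2 (3 equiv) to give 17.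

Step 15 (last 4→6 coupling). A trimeric cation must reach the doubly flanked C6 of 3, and C6 of unit Y of a second trimer competes. The fallback sets out from 16 and comes back at 19, and is convergent (two plus two). 4 is coupled with 3 (5 equiv; TMSOTf, CH2Cl2, −78 → −30 °C) at the monomer stage to give the dimer Y–Z, tetra-O-benzylepicatechin-(4β→6)-8-bromo-tetra-O-benzylepicatechin F5. 16 is then coupled with F5 (1.5 equiv; TMSOTf, CH2Cl2, −78 °C) at the free C8 of unit Y to give 19. This also makes step 14 unnecessary.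

Further compounds

F1 | step 9 | 2,3-cis-5,7-bis(benzyloxy)-2-[4-(benzyloxy)phenyl]chroman-3-ol, racemate (both enantiomers written) | O[C@@H]1Cc2c(OCc3ccccc3)cc(OCc3ccccc3)cc2O[C@@H]1c1ccc(OCc2ccccc2)cc1.O[C@H]1Cc2c(OCc3ccccc3)cc(OCc3ccccc3)cc2O[C@H]1c1ccc(OCc2ccccc2)cc1
F2 | step 12 | (2R,3R,4S)-8-bromo-4-(2-ethoxyethoxy)-5,7,4'-tri-O-benzylepiafzelechin | O[C@@H]1[C@@H](OCCOCC)c2c(OCc3ccccc3)cc(OCc3ccccc3)c(Br)c2O[C@@H]1c1ccc(OCc2ccccc2)cc1
F3 | step 12 | 8-bromo-4β-[(2,6-dimethylphenyl)sulfanyl]-5,7,4'-tri-O-benzylepiafzelechin | O[C@@H]1[C@@H](Sc3c(C)cccc3C)c2c(OCc3ccccc3)cc(OCc3ccccc3)c(Br)c2O[C@@H]1c1ccc(OCc2ccccc2)cc1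
F4 | step 12 | dimer W–X with 4β-[(2,6-dimethylphenyl)sulfanyl] on unit X | O[C@@H]1[C@@H](c3c(OCc5ccccc5)c(Br)c4O[C@H](c5ccc(OCc6ccccc6)cc5)[C@H](O)[C@@H](Sc5c(C)cccc5C)c4c3OCc3ccccc3)c2c(OCc3ccccc3)c(Br)c(OCc3ccccc3)c(Br)c2O[C@@H]1c1ccc(OCc2ccccc2)c(OCc2ccccc2)c1
F5 | step 15 | dimer Y–Z: 5,7,3',4'-tetra-O-benzylepicatechin-(4β→6)-8-bromo-5,7,3',4'-tetra-O-benzylepicatechin | O[C@@H]1[C@@H](c3c(OCc5ccccc5)c(Br)c4O[C@H](c5ccc(OCc6ccccc6)c(OCc6ccccc6)c5)[C@H](O)Cc4c3OCc3ccccc3)c2c(OCc3ccccc3)cc(OCc3ccccc3)cc2O[C@@H]1c1ccc(OCc2ccccc2)c(OCc2ccccc2)c1
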